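**Retrosynthetic overview**

- The acid at C6 comes from its tert-butyl ester. The (1E,3E)-diene is cut at its central single bond into an (E)-alkenylboronate on the chroman and an (E)-trisubstituted vinyl iodide made from dihydro-β-ionone (Suzuki coupling).
- The dihydropyran ring of the chroman is opened at the O1–C8a bond. A tertiary alkoxide on C2, released by base-induced opening of an oxirane that spans C2 and the first side-chain carbon, closes the ring by displacing fluoride from C8a. The same operation turns the CH2Cl arm into the C2-ethynyl handle.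
- Enabling feature: on the benzene ring C8a lies para to C6, which carries the carboxyl group, so C8a is activated for addition–elimination. C2 is a fully substituted carbinol carbon next to side-chain unsaturation, so it can be stored as the quaternary carbon of a Sharpless oxirane.
- The epoxy chloride comes from an (E)-allylic alcohol by Sharpless epoxidation and Appel chlorination; the allylic alcohol comes from tert-butyl 3-bromo-4-fluorobenzoate by Heck reaction, olefination and reduction.
- Ring order: the benzene and cyclohexene rings are bought; a temporary oxirane is made in step 4; the dihydropyran ring is closed in step 6 as the oxirane is consumed.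

Key step: step 6

Assumption: tert-butyl 3-bromo-4-fluorobenzoate is taken as a catalogue compound (otherwise one esterification from 3-bromo-4-fluorobenzoic acid). The stereocentre of the target is C2 of the chroman and is (R).

**Route**

Step 1
Reactants: 1 tert-butyl 3-bromo-4-fluorobenzoate; 2 but-3-en-2-ol (racemic)
Product: 3 tert-butyl 4-fluoro-3-(3-oxobutyl)benzoate
Conditions: Pd(OAc)2 (2 mol%), P(o-tol)3 (4 mol%), NaHCO3 (2 equiv), DMF, 110 °C
Reagents that add atoms: none
Why: Heck arylation of an allylic alcohol: the aryl group adds to the terminal alkene carbon and β-hydride elimination toward the carbinol carbon gives the enol and hence the methyl ketone, so the stereocentre of 2 is lost, while the C–F bond and the tert-butyl ester should not react under weakly basic conditions.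

Step 2
Reactants: 3 tert-butyl 4-fluoro-3-(3-oxobutyl)benzoate
Product: 4 tert-butyl 3-[(3E)-5-ethoxy-3-methyl-5-oxopent-3-en-1-yl]-4-fluorobenzoate
Conditions: (EtO)2P(O)CH2CO2Et (1.5 equiv), NaH (1.4 equiv), THF, 0 to 40 °C; chromatography to remove the (Z)-isomer
Reagents that add atoms: triethyl phosphonoacetate, CCOC(=O)CP(=O)(OCC)OCC
Why: Horner–Wadsworth–Emmons olefination of the methyl ketone should give mainly the (E)-enoate (ester trans to the larger CH2CH2Ar group); the minor (Z)-isomer must be removed because the alkene geometry later fixes the configuration of the quaternary carbon.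

Step 3
Reactants: 4 tert-butyl 3-[(3E)-5-ethoxy-3-methyl-5-oxopent-3-en-1-yl]-4-fluorobenzoate
Product: 5 tert-butyl 4-fluoro-3-[(3E)-5-hydroxy-3-methylpent-3-en-1-yl]benzoate
Conditions: i-Bu2AlH (2.2 equiv), CH2Cl2, −78 °C; aq. potassium sodium tartrate
Reagents that add atoms: none
Why: Chemoselective aluminium hydride 1,2-reduction: the unhindered conjugated ethyl ester should be reduced to the allylic alcohol at −78 °C much faster than the hindered aryl tert-butyl ester, with the alkene geometry retained.

Step 4
Reactants: 5 tert-butyl 4-fluoro-3-[(3E)-5-hydroxy-3-methylpent-3-en-1-yl]benzoate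
Product: 6 tert-butyl 4-fluoro-3-{2-[(2R,3R)-3-(hydroxymethyl)-2-methyloxiran-2-yl]ethyl}benzoate
Conditions: Ti(OiPr)4 (10 mol%), D-(−)-diethyl tartrate (12 mol%), t-BuOOH (2 equiv), 4 Å molecular sieves, CH2Cl2, −20 °C
Reagents that add atoms: tert-butyl hydroperoxide, CC(C)(C)OO
Why: Sharpless asymmetric epoxidation: the (E)-trisubstituted allylic alcohol is a geraniol-type substrate, for which the D-(−)-tartrate catalyst should give the (2R,3R)-epoxy alcohol, so both new stereocentres, including the quaternary carbon that becomes C2 of the chroman, are set by the catalyst.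

Step 5
Reactants: 6 tert-butyl 4-fluoro-3-{2-[(2R,3R)-3-(hydroxymethyl)-2-methyloxiran-2-yl]ethyl}benzoate
Product: 7 tert-butyl 3-{2-[(2R,3S)-3-(chloromethyl)-2-methyloxiran-2-yl]ethyl}-4-fluorobenzoate
Conditions: PPh3 (1.3 equiv), CCl4, NaHCO3 (0.2 equiv), reflux
Reagents that add atoms: carbon tetrachloride, ClC(Cl)(Cl)Cl
Why: Appel chlorination replaces the primary hydroxyl by chloride under buffered, near-neutral conditions without opening the oxirane; no stereocentre is touched (the descriptor of the oxirane CH changes from R to S only because CH2Cl outranks the ring carbon).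

Step 6
Reactants: 7 tert-butyl 3-{2-[(2R,3S)-3-(chloromethyl)-2-methyloxiran-2-yl]ethyl}-4-fluorobenzoate
Product: 10 tert-butyl (2R)-2-ethynyl-2-methyl-3,4-dihydro-2H-chromene-6-carboxylate, via chloroallylic lithium alkoxide 8 (not isolated), via dilithium alkynyl alkoxide 9 (not isolated)
Conditions: LiN(i-Pr)2 (3.1 equiv), THF, −78 to −20 °C; then DMPU, 50 °C; aq. NH4Cl
Reagents that add atoms: none
Why: Proposed new method: LiN(i-Pr)2 removes a proton of the CH2Cl group of 7 with opening of the strained oxirane at its CH carbon (8), a second elimination of HCl gives the alkyne and the third equivalent of base leaves the lithium acetylide–tertiary alkoxide 9; on warming in THF/DMPU the alkoxide adds to the fluorine-bearing arene carbon para to the ester, the Meisenheimer anion is stabilised by the ester carbonyl, and loss of fluoride forms the O–aryl bond. The closest known reactions are the base-induced conversion of 2,3-epoxy chlorides into propargylic alcohols and the intramolecular SNAr etherification of tertiary alkoxides on 4-fluorobenzoates, which have not been run as one domino sequence, hence the label. The dihydropyran ring closes by a 6-exo-trig addition–elimination at the aryl carbon. No stereocentre is created: the C–O bond of the oxirane quaternary carbon is never broken, so its (R) configuration from the Sharpless step becomes (R) at C2, while the second oxirane stereocentre is consumed as an alkyne carbon. The step needs deprotonation at CH2Cl to outrun ortho-lithiation of the fluoroarene and attack on the ester, which the bulky amide base, the low temperature of the first stage and the tert-butyl ester should secure, and only the tertiary alkoxide can reach the C–F carbon through a six-membered transition state, so the acetylide stays a spectator until work-up.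

Step 7
Reactants: 10 tert-butyl (2R)-2-ethynyl-2-methyl-3,4-dihydro-2H-chromene-6-carboxylate
Product: 11 tert-butyl (2R)-2-methyl-2-[(E)-2-(4,4,5,5-tetramethyl-1,3,2-dioxaborolan-2-yl)ethenyl]-3,4-dihydro-2H-chromene-6-carboxylate
Conditions: pinacolborane (1.5 equiv), Cp2Zr(H)Cl (10 mol%), Et3N (10 mol%), neat, 60 °C
Reagents that add atoms: pinacolborane, CC1(C)OBOC1(C)C
Why: Zirconocene-hydride-catalysed syn hydroboration of the terminal alkyne places boron on the terminal carbon and should give the (E)-alkenylboronate; the ester and the aryl ether are inert.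

Step 8
Reactants: 12 dihydro-β-ionone, 4-(2,6,6-trimethylcyclohex-1-en-1-yl)butan-2-one
Product: 14 2-(but-3-yn-1-yl)-1,3,3-trimethylcyclohex-1-ene, via terminal enol diethyl phosphate 13 (not isolated)
Conditions: LiN(i-Pr)2 (1.05 equiv), THF, −78 °C; ClP(O)(OEt)2, −78 °C to rt; then LiN(i-Pr)2 (2.3 equiv), −78 °C to rt; aq. NH4Cl
Reagents that add atoms: none
Why: Negishi's one-flask conversion of a methyl ketone into a terminal alkyne: kinetic deprotonation at the methyl group, O-phosphorylation to the terminal enol phosphate and amide-induced elimination of diethyl phosphate.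

Step 9
Reactants: 14 2-(but-3-yn-1-yl)-1,3,3-trimethylcyclohex-1-ene
Product: 16 2-[(3E)-4-iodo-3-methylbut-3-en-1-yl]-1,3,3-trimethylcyclohex-1-ene, via alkenyldimethylalane 15 (not isolated)
Conditions: AlMe3 (2 equiv), Cp2ZrCl2 (0.25 equiv), CH2Cl2, 0 °C to rt; then I2, THF, −30 to 0 °C
Reagents that add atoms: trimethylaluminium, C[Al](C)C; iodine, II
Why: Negishi zirconium-catalysed carboalumination adds methyl and aluminium syn across the terminal alkyne with aluminium on the terminal carbon, and iodinolysis with retention should give the (E)-trisubstituted vinyl iodide.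

Step 10
Reactants: 11 tert-butyl (2R)-2-methyl-2-[(E)-2-(4,4,5,5-tetramethyl-1,3,2-dioxaborolan-2-yl)ethenyl]-3,4-dihydro-2H-chromene-6-carboxylate; 16 2-[(3E)-4-iodo-3-methylbut-3-en-1-yl]-1,3,3-trimethylcyclohex-1-ene
Product: 17 tert-butyl (2R)-2-methyl-2-[(1E,3E)-4-methyl-6-(2,6,6-trimethylcyclohex-1-en-1-yl)hexa-1,3-dien-1-yl]-3,4-dihydro-2H-chromene-6-carboxylate
Conditions: Pd(PPh3)4 (5 mol%), aq. K3PO4 (3 equiv), THF, 50 °C, degassed
Reagents that add atoms: none
Why: Suzuki–Miyaura coupling of an (E)-alkenylboronate with an (E)-alkenyl iodide proceeds with retention at both alkenes and should give the (1E,3E)-diene; the mild aqueous base leaves the tert-butyl ester and the tertiary allylic aryl ether intact.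

Step 11
Reactants: 17 tert-butyl (2R)-2-methyl-2-[(1E,3E)-4-methyl-6-(2,6,6-trimethylcyclohex-1-en-1-yl)hexa-1,3-dien-1-yl]-3,4-dihydro-2H-chromene-6-carboxylate
Product: 18 (2R)-2-methyl-2-[(1E,3E)-4-methyl-6-(2,6,6-trimethylcyclohex-1-en-1-yl)hexa-1,3-dien-1-yl]-3,4-dihydro-2H-chromene-6-carboxylic acid (CNP0265961.1)
Conditions: powdered KOH (8 equiv), THF, 25 °C; then 0.5 M HCl to pH 4, 0 °C
Reagents that add atoms: potassium hydroxide, [K+].[OH-]
Why: Cleavage of the tert-butyl benzoate by poorly solvated hydroxide (acyl–oxygen cleavage) avoids strong acid, which could ionise the tertiary dienylic C2–O bond or cyclise the polyene; C2 is not affected.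

**Compound list**

1 | tert-butyl 3-bromo-4-fluorobenzoate | CC(C)(C)OC(=O)c1ccc(F)c(Br)c1 | starting material
2 | but-3-en-2-ol (racemic) | CC(O)C=C | starting material
3 | tert-butyl 4-fluoro-3-(3-oxobutyl)benzoate | CC(=O)CCc1cc(C(=O)OC(C)(C)C)ccc1F | intermediate
4 | tert-butyl 3-[(3E)-5-ethoxy-3-methyl-5-oxopent-3-en-1-yl]-4-fluorobenzoate | CCOC(=O)/C=C(\C)CCc1cc(C(=O)OC(C)(C)C)ccc1F | intermediate
5 | tert-butyl 4-fluoro-3-[(3E)-5-hydroxy-3-methylpent-3-en-1-yl]benzoate | OC/C=C(\C)CCc1cc(C(=O)OC(C)(C)C)ccc1F | intermediate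
6 | tert-butyl 4-fluoro-3-{2-[(2R,3R)-3-(hydroxymethyl)-2-methyloxiran-2-yl]ethyl}benzoate | OC[C@H]1O[C@]1(C)CCc2cc(C(=O)OC(C)(C)C)ccc2F | intermediate
7 | tert-butyl 3-{2-[(2R,3S)-3-(chloromethyl)-2-methyloxiran-2-yl]ethyl}-4-fluorobenzoate | ClC[C@H]1O[C@]1(C)CCc2cc(C(=O)OC(C)(C)C)ccc2F | intermediate
8 | lithium (3R)-5-[5-(tert-butoxycarbonyl)-2-fluorophenyl]-1-chloro-3-methylpent-1-en-3-olate (alkene geometry left open; both isomers eliminate to 9) | ClC=C[C@@]([O-])(C)CCc1cc(C(=O)OC(C)(C)C)ccc1F.[Li+] | intermediate
9 | dilithium (3R)-5-[5-(tert-butoxycarbonyl)-2-fluorophenyl]-3-methylpent-1-yn-1-id-3-olate | [Li+].[Li+].[C-]#C[C@@]([O-])(C)CCc1cc(C(=O)OC(C)(C)C)ccc1F | intermediate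
10 | tert-butyl (2R)-2-ethynyl-2-methyl-3,4-dihydro-2H-chromene-6-carboxylate | C#C[C@@]1(C)CCc2cc(C(=O)OC(C)(C)C)ccc2O1 | intermediate
11 | tert-butyl (2R)-2-methyl-2-[(E)-2-(4,4,5,5-tetramethyl-1,3,2-dioxaborolan-2-yl)ethenyl]-3,4-dihydro-2H-chromene-6-carboxylate | CC1(C)OB(/C=C/[C@@]2(C)CCc3cc(C(=O)OC(C)(C)C)ccc3O2)OC1(C)C | intermediate
12 | dihydro-β-ionone, 4-(2,6,6-trimethylcyclohex-1-en-1-yl)butan-2-one | CC(=O)CCC1=C(C)CCCC1(C)C | starting material
13 | diethyl 4-(2,6,6-trimethylcyclohex-1-en-1-yl)but-1-en-2-yl phosphate | C=C(CCC1=C(C)CCCC1(C)C)OP(=O)(OCC)OCC | intermediate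
14 | 2-(but-3-yn-1-yl)-1,3,3-trimethylcyclohex-1-ene | C#CCCC1=C(C)CCCC1(C)C | intermediate
15 | dimethyl[(1E)-2-methyl-4-(2,6,6-trimethylcyclohex-1-en-1-yl)but-1-en-1-yl]alane | C[Al](C)/C=C(\C)CCC1=C(C)CCCC1(C)C | intermediate
16 | 2-[(3E)-4-iodo-3-methylbut-3-en-1-yl]-1,3,3-trimethylcyclohex-1-ene | I/C=C(\C)CCC1=C(C)CCCC1(C)C | intermediate
17 | tert-butyl (2R)-2-methyl-2-[(1E,3E)-4-methyl-6-(2,6,6-trimethylcyclohex-1-en-1-yl)hexa-1,3-dien-1-yl]-3,4-dihydro-2H-chromene-6-carboxylate | CC1=C(CC/C(C)=C/C=C/[C@@]2(C)CCc3cc(C(=O)OC(C)(C)C)ccc3O2)C(C)(C)CCC1 | intermediate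
18 | (2R)-2-methyl-2-[(1E,3E)-4-methyl-6-(2,6,6-trimethylcyclohex-1-en-1-yl)hexa-1,3-dien-1-yl]-3,4-dihydro-2H-chromene-6-carboxylic acid | CC1=C(CC/C(C)=C/C=C/[C@@]2(C)CCc3cc(C(=O)O)ccc3O2)C(C)(C)CCC1 | target

**Step count and risks**

Total step count: 11. Longest linear sequence: 9 steps (steps 1 to 7, then 10 and 11, counted from 1).

Steps most likely to fail:

1. Step 6 (proposed new method). The amide base may metalate the fluoroarene next to fluorine (followed by loss of LiF and amine addition to the aryne), the lithium alkoxide may close the ring too slowly so that intermolecular attack on the ester competes, or the domino may stall at the chloroallylic stage. The fallback uses known chemistry only, sets out from 6 and comes back at 10; it opens the oxirane reductively instead of by base. Compound 6 is converted with I2, PPh3 and imidazole (CH2Cl2, 0 °C) into tert-butyl 4-fluoro-3-{2-[(2R,3S)-3-(iodomethyl)-2-methyloxiran-2-yl]ethyl}benzoate F1. Zinc dust in refluxing ethanol should give, by reductive β-elimination with the quaternary C–O bond retained, tert-butyl 4-fluoro-3-[(3R)-3-hydroxy-3-methylpent-4-en-1-yl]benzoate F2. KN(SiMe3)2 in THF (0 °C to rt) closes the O–aryl bond by the well-precedented intramolecular SNAr to tert-butyl (2R)-2-ethenyl-2-methyl-3,4-dihydro-2H-chromene-6-carboxylate F3. Ozonolysis (O3, CH2Cl2/MeOH, −78 °C; Me2S) gives tert-butyl (2R)-2-formyl-2-methyl-3,4-dihydro-2H-chromene-6-carboxylate F4, which cannot epimerise, and Ohira–Bestmann homologation (dimethyl (1-diazo-2-oxopropyl)phosphonate, K2CO3, MeOH) returns 10.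

2. Step 3. Chemoselectivity may be lost, with partial reduction of the aryl tert-butyl ester alongside the enoate. The fallback sets out from 4 and comes back at 5; it separates the two esters chemically instead of kinetically. The ethyl ester of 4 is saponified (LiOH, THF/H2O, 40 °C; the tert-butyl benzoate should survive) to (2E)-5-[5-(tert-butoxycarbonyl)-2-fluorophenyl]-3-methylpent-2-enoic acid F5. This is activated with isobutyl chloroformate and N-methylmorpholine (THF, −15 °C) as the mixed anhydride isobutyl (2E)-5-[5-(tert-butoxycarbonyl)-2-fluorophenyl]-3-methylpent-2-enoyl carbonate F6 and reduced in the same flask with NaBH4 (THF/H2O, 0 °C) to 5.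

3. Step 11. Cleavage of the hindered, electron-rich tert-butyl benzoate may be incomplete, and forcing it risks isomerisation or loss of the diene and ionisation of the tertiary allylic ether. The fallback sets out from 10 and comes back at 18; it moves the deprotection in front of the diene construction, where acid is tolerable. Compound 10 is treated with CF3CO2H in CH2Cl2 at 0 °C to give (2R)-2-ethynyl-2-methyl-3,4-dihydro-2H-chromene-6-carboxylic acid F7. Hydroboration with pinacolborane (2.5 equiv, Cp2Zr(H)Cl cat., Et3N; the acyloxyboronate formed from the acid is cleaved on aqueous work-up) gives (2R)-2-methyl-2-[(E)-2-(4,4,5,5-tetramethyl-1,3,2-dioxaborolan-2-yl)ethenyl]-3,4-dihydro-2H-chromene-6-carboxylic acid F8. Suzuki coupling of F8 with 16 (Pd(PPh3)4, aq. K3PO4, 4 equiv, THF, 50 °C; acidification to pH 4) should give 18 directly.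

Further compounds
F1 | step 6 | tert-butyl 4-fluoro-3-{2-[(2R,3S)-3-(iodomethyl)-2-methyloxiran-2-yl]ethyl}benzoate | IC[C@H]1O[C@]1(C)CCc2cc(C(=O)OC(C)(C)C)ccc2F
F2 | step 6 | tert-butyl 4-fluoro-3-[(3R)-3-hydroxy-3-methylpent-4-en-1-yl]benzoate | C=C[C@@](O)(C)CCc1cc(C(=O)OC(C)(C)C)ccc1F
F3 | step 6 | tert-butyl (2R)-2-ethenyl-2-methyl-3,4-dihydro-2H-chromene-6-carboxylate | C=C[C@@]1(C)CCc2cc(C(=O)OC(C)(C)C)ccc2O1
F4 | step 6 | tert-butyl (2R)-2-formyl-2-methyl-3,4-dihydro-2H-chromene-6-carboxylate | O=C[C@@]1(C)CCc2cc(C(=O)OC(C)(C)C)ccc2O1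
F5 | step 3 | (2E)-5-[5-(tert-butoxycarbonyl)-2-fluorophenyl]-3-methylpent-2-enoic acid | OC(=O)/C=C(\C)CCc1cc(C(=O)OC(C)(C)C)ccc1F
F6 | step 3 | isobutyl (2E)-5-[5-(tert-butoxycarbonyl)-2-fluorophenyl]-3-methylpent-2-enoyl carbonate | CC(C)COC(=O)OC(=O)/C=C(\C)CCc1cc(C(=O)OC(C)(C)C)ccc1F
F7 | step 11 | (2R)-2-ethynyl-2-methyl-3,4-dihydro-2H-chromene-6-carboxylic acid | C#C[C@@]1(C)CCc2cc(C(=O)O)ccc2O1
F8 | step 11 | (2R)-2-methyl-2-[(E)-2-(4,4,5,5-tetramethyl-1,3,2-dioxaborolan-2-yl)ethenyl]-3,4-dihydro-2H-chromene-6-carboxylic acid | CC1(C)OB(/C=C/[C@@]2(C)CCc3cc(C(=O)O)ccc3O2)OC1(C)C
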